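- A small charge of L stops making product early: Tuesday's X and Z together read 16.0% at 30.0 h and 16.0% at 50.0 h, and Thursday's, with more L, read 25.7% and 25.5% at the same times.

all flasks: D 0.050 M; Q 0.050 M
- Tuesday's: J 0.050 M; L 2.5 mM; run made earlier
- Sunday's: J 0.091 M; L 2.5 mM; run made earlier
- Thursday's: J 0.075 M; L 3.8 mM; run made earlier
- violet: J 0.150 M; L 8.0 mM; time 4.0 d
- blue: J 0.0750 M; L 2.5 mM; time 4.0 d

- Tuesday's (time / h: X / %, Z / %): 4.00: 5.3, 2.7; 12.0: 6.0, 4.4; 20.0: 6.7, 7.5; 30.0: 8.2, 7.8; 50.0: 8.7, 7.3
- Sunday's (time / h: X / %, Z / %): 10.0: 8.0, 2.8; 20.0: 9.5, 8.2; 30.0: 9.4, 9.7; 40.0: 9.7, 9.0; 50.0: 7.6, 10.0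
- Thursday's (time / h: X / %, Z / %): 10.0: 10.2, 5.9; 20.0: 10.5, 9.8; 30.0: 14.1, 11.6; 40.0: 13.9, 11.0; 50.0: 13.5, 12.0

(standard deviation of a reading: 1 percentage point)

- L is single-handed; D and Q are mirror images of each other, charged as a racemate, each of them at the stated concentration

1. which of the two ends with the higher share of X in all that became X or Z ("neither" if they lie within 2 percentage points) (violet / blue / neither)
2. share of X in all that became X or Z, violet
3. share of X in all that became X or Z, blue

- One extreme is kinetic control: X and Z never change after they form, so the share of X stays at Tuesday's first reading, 66.2%.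
- The other is thermodynamic control: the share goes straight to its end value. I replace the last readings of the three runs by their mean, 50.2%, and call that even.
- The flask lies between them, and the lead tells where. I define the lead as (X − Z)/(X + Z); the share stands above even by 0.5 of it.
- Tuesday's lead reads 0.325 at 4.00 h and 0.154 at 12.0 h. That gives a reading of 7.41 h, the lead's half-life.
- I assume violet and blue also stop making product by 30.0 h. The rest of the 4.0 d then holds 8.90 half-lives, so the share ends 0.034 percentage points above even, about 50.0% in both flasks.
- The scatter is large, but with a half-life of twice that the excess is 0.74 points, less than the margin 2 points.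
- The forecast gives violet 51.5%, blue 52.5% and neither, holding that “the early selectivity fades as the catalyst changes”. Its shares stand a little above mine, and its choice is the same.

Violet gives 50.0% and blue 50.0%, so the answer is neither.

    J + L + D → L + X (k = 3.10 M⁻² min⁻¹)
    J + L → G (k = 0.0251 M⁻¹ min⁻¹)
    J + L + Q → L + Z (k = 1.14 M⁻² min⁻¹)
    X ⇌ Z (k = 0.00102 min⁻¹)

In blue, the exchange X ⇌ Z has a relaxation half-life of 0.236 d, short against the 4.0 d. Blue read at 25 h shows a share of 53.3%, a lead of 0.0654, with L still at 9.96% of its charge. My half-life puts 9.58 half-lives between that reading and the end, a count that leaves aside the product still forming after it, and blue at the end holds X 9.32% and Z 9.32%.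

The numbers in the tables stem from a simulated flask on assumed constants, noise included.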